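Saturday's flask read 71% of target at 80.0 min, more than the 0% read in Monday's at that time, though the two shared reagent charge and temperature and differed in substrate.

the same everywhere: reagent 2.16 M
- Monday's: substrate 0.40 M; temperature 55 °C; run made earlier
- Tuesday's: substrate 0.86 M; temperature 80 °C; run made earlier
- Saturday's: substrate 1.7 M; temperature 55 °C; run made earlier
- south-west: substrate 0.50 M; at 100 °C throughout; time 2.0 h
- south-east: substrate 1.8 M; at 60 °C until 25 min, from then on at 100 °C; time 2.0 h

- Monday's (time / min: target / %): 6.00: 61; 12.0: 42; 25.0: 12; 40.0: 7; 80.0: 0
- Tuesday's (time / min: target / %): 6.00: 17; 12.0: 6; 20.0: 7; 30.0: 1
- Saturday's (time / min: target / %): 15.0: 81; 30.0: 78; 50.0: 73; 60.0: 75; 80.0: 71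

(each reading ± 2 percentage points)

* which of the two ends with the higher amount of target, in percent of the substrate charged ("neither" if they lie within 2 percentage points) (south-west / south-east / neither)
* target at the end, in percent of the substrate charged, south-west
* target at the end, in percent of the substrate charged, south-east



I ran the flask in slow motion. In the first instants I took substrate and reagent to form target, one reagent to each substrate; Monday's flask already showed 61% at 6.00 min and was falling. In the middle, I took target to take up a second reagent and go to something no reading shows. In Monday's flask reagent stood in surplus, so I treated that loss as pseudo-first-order, whose integrated rate is an exponential. Its readings gave a half-life of about 8.10 min, shorter than the 2.0 h asked.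

At the end, I expected the loss to stop when reagent ran out. So I carried the reagent ceiling, 80.0% for south-east: substrate minus the reagent surplus over substrate, as a share of substrate, or reagent over substrate where reagent is the smaller charge. In south-east I took reagent as the limiting reagent of this stage, with 0.360 M over substrate. For Saturday's flask the charges give 72.9%, and its late readings lay between 71% and 75%. South-west has more reagent than both steps ask for, so I expected no target there. I expected the ceiling in south-east, though no run went as hot as the second temperature.

The forecast said south-east, with 0% for south-west and 80% for south-east: “Heating only speeds its arrival, barring unseen thermal loss”.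

South-west ended at 0% and south-east at 80.0%, the ceiling of 80.0%, with 0% of its reagent left, so south-east held more.

    reagent + target → over-reaction product (k = 0.00120 M⁻¹ s⁻¹, Ea = 76.0 kJ mol⁻¹)
    substrate + reagent → target, rate k2*[substrate]*[reagent]^0.5 (k = 0.0310 M⁻⁰·⁵ s⁻¹, Ea = 72.0 kJ mol⁻¹)
    (constants at 60 °C)

In south-east at 0.00489 h, the turning of substrate into target used reagent 24 times as fast as the turning of target into over-reaction product. At that moment the half-life of substrate by its step was 0.33 min, against 0.18 h for reagent by the step to over-reaction product. South-east's target moved by 5 points with reagent at 2.07 M or 2.25 M, the other charges and the time held. In the neighbour with 1.3 M of reagent, otherwise south-east, the ceiling is 72.2%. That flask gave 70.1% of target, with 28.9% substrate and 1.08% over-reaction product.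

(The data come from a simulation from invented constants.)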